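## Analysis of the target

The target is a 2-aryl-3-(hydroxymethyl)-2,3-dihydrobenzofuran neolignan. Its numbering here is O1, C2, C3, ring A = C3a to C7a, C9 for the carbinol carbon on C3, and C1' for the ipso carbon of the 4-hydroxy-3,5-dimethoxyphenyl (syringyl) ring on C2. Ring A carries a methoxy group at C7 and an acetyl group at C5, para to the ring oxygen. There are two stereocentres, C2 (S) and C3 (R), which are adjacent and trans; nothing else in the flat molecule can relay stereochemistry, so both must be set absolutely. The sensitive groups are the free phenol para to the benzylic C2–O1 bond (reversible ionisation under acid, oxidation by periodate), the aryl methyl ketone (attacked by organolithiums and hydride) and the primary alcohol. C3 is benzylic and β to O1, so any carbonyl group at C9 invites enolisation and ring opening by loss of the O1 phenoxide. The difficulty is therefore to form the C2–C1' and C3–C9 bonds with control of both centres, without building the ring by a long linear sequence. The strategy rests on the C2–C3 bond being the former C2=C3 double bond of a benzofuran: C2 is the acidic position (lithiation, then boron), and C3 becomes nucleophilic once boron on C2 is four-coordinate, so an aryl group and a carbon electrophile can be added across C2=C3 trans to each other.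

## Retrosynthetic reasoning

**21 to 20.** The phenol and the ketone of target 21 are released last from alcohol 20, where they are a methoxymethyl ether and a dioxolane. No skeletal bond is cut. Both masks fall in one acid step, and the phenol stays protected through every oxidising and basic step.

**20 to 17 to 16.** The C9–O bond is traced to an alkene. Oxidative cleavage of the propenyl group of 17 gives aldehyde 19 through diol 18, and 19 is reduced in the same flask to 20. Compound 17 is the positional isomer of allyl compound 16. The cut is made here because the carbon electrophile that the key step accepts is an allyl unit whose inner CH2 becomes C9; the two outer carbons are sacrificed. The forward steps must move the double bond by exactly one position and must never let aldehyde 19 enolise.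

**16 to 15.** The C2–H bond is traced to the C2–B bond of boronic ester 15. Boron is the handle that made the C2–C1' bond, and it has to be exchanged for hydrogen with retention so that the syringyl ring stays trans to the C3 substituent.

**15 to 7, 11 and 12 (key disconnection).** The C2–C1' and C3–C9 bonds are cut together. Benzofuran 7 is lithiated at C2 to give 13, which adds to aryl boronic ester 11 to give boronate 14. Allylation of 14 at C3 by the allyl cation equivalent that palladium and a chiral diphosphine generate from allyl acetate 12 triggers migration of the syringyl group from boron to C2. The cut is placed here because it turns the stereochemical problem into the addition of two groups across a flat, easily made heteroaromatic double bond. The whole carbon skeleton and both stereocentres arise in one operation from three simple pieces, and the ring needs no closure step.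

**7 to 6 to 4 to 2 and 3, and 2 to 1.** The dioxolane of 7 comes from ketone 6. The furan ring of 6 is cut at O1–C2 and C3–C3a: ortho-alkynylphenol 4 cyclises through ethynylphenol 5, and 4 comes from iodophenol 2 and ethynyltrimethylsilane 3. Iodophenol 2 is apocynin 1 iodinated ortho to the hydroxyl group. Apocynin already holds the acetyl, methoxy and oxygen substituents of ring A in the right places.

**11 to 9 to 8.** The C–B bond of 11 comes from aryllithium 10, made by bromine–lithium exchange on 9, the methoxymethyl ether of commercial 4-bromo-2,6-dimethoxyphenol 8.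

## Alternatives that were turned down

**Alternative 1:** The ring is opened at the aryl ether bond O1–C7a. Both stereocentres would be set in an open chain by an auxiliary-controlled syn aldol reaction. After removal of the auxiliary and protection of the primary alcohol, the fluoroarene alcohol A1 would be deprotonated at the C2 hydroxyl with KN(SiMe3)2, and the alkoxide would displace fluoride at C7a to give ester A2.

- For it: the absolute configuration comes from a well-understood auxiliary, and the C–O closure touches neither stereocentre. On predictability of the stereochemical outcome it is stronger than the chosen route.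
- Against it: the fluoride is activated only by one para ester, a modest acceptor. It is flanked by the C7 methoxy donor and the branched benzylic carbon, so the displacement needs forcing basic conditions on a substrate with a benzylic C3–H.
- Against it: the ester must later be turned into the acetyl group, and the auxiliary, trityl and silyl groups each cost steps. The ring A fluoroarene is not a commercial pattern, and the sequence is linear and clearly longer.
- In exchange, the chosen route offers convergence and a ring that is already present before the stereocentres are made.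

**Alternative 2:** The C2–C3 bond is cut. Aryldiazoacetate A3 would lose nitrogen on Rh2(R-PTTL)4 (or its enantiomer). The rhodium carbene would insert into the benzylic O–CH2 bond to close the ring, and NaOMe would then epimerise C3 to give the trans ester A4.

- For it: this ring construction is well precedented for 2-aryl-2,3-dihydrobenzofuran-3-carboxylates, so on precedent it is stronger than the chosen route.
- For it: C9 arrives as an ester, one reduction away from the carbinol, whereas the chosen route spends two steps trimming an allyl group.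
- Against it: A3 needs an aryl ether and an arylacetate built on the 1,2,3,5-substituted ring A, then diazo transfer, all in a linear sequence.
- Against it: the insertion gives mainly the cis isomer, so the correct relative configuration depends on a base epimerisation next to the O1 leaving group. The C7 methoxy group beside the ether oxygen changes the conformation on which the enantioselectivity depends.
- The chosen route joins three fragments of similar size late, in one step. This alternative is kept as the reserve for the key step.

**Alternative 3:** The C2–C1' and C3–C3a bonds are cut. The boronate from aryllithium 10 and the (E)-alkenyl boronic ester A5 would be coupled with ring A bromide A6 under Pd(OAc)2 and a chiral MandyPhos ligand. The syringyl group would shift from boron to C2 as palladium delivers ring A to C3, giving boronic ester A7.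

- For it: it is also a three-component, catalyst-controlled assembly, the reaction class is established, and C9 is already at the alcohol oxidation level. On precedent and on the C9 oxidation level it is stronger than the chosen route.
- Against it: β-substituted alkenyl boronates are the less reactive partners in this coupling, and A6 is electron-rich and ortho-substituted, so oxidative addition is slow and direct biaryl coupling competes.
- Against it: A7 is still open-chain. The C–B bond must be oxidised, the ring A phenol must be freed selectively beside a second methoxymethyl ether, and the C2–O1 bond must then be closed.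
- Against it: O1 has to take the place of boron with net retention. An invertive displacement would give the cis ring, so the closure must go through the benzylic cation, and C2 is then not set by the key step at all.
- The chosen route keeps the heterocycle intact from the start and replaces boron by hydrogen in a single stereoretentive step.

Key step: step 7

Remark 1: the target SMILES is read as the (2S,3R) isomer, in which the syringyl ring on C2 and the C9 carbinol on C3 are trans.

Remark 2: which enantiomer of BINAP gives the (2S,3S) configuration of 15 cannot be assigned with certainty beforehand. The sense of induction is to be established on the first run of step 7.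

## Route

Step 1
Reactants: 1 apocynin (1-(4-hydroxy-3-methoxyphenyl)ethan-1-one)
Product: 2 1-(4-hydroxy-3-iodo-5-methoxyphenyl)ethan-1-one
Conditions: NIS (1.05 equiv), p-TsOH·H2O (10 mol%), MeCN, rt
Reagents that add atoms: N-iodosuccinimide, O=C1CCC(=O)N1I
Why: Electrophilic aromatic iodination; the hydroxyl group is the strongest activator and its para position is blocked by the acetyl group, so iodine should enter the free ortho position.

Step 2
Reactants: 2 1-(4-hydroxy-3-iodo-5-methoxyphenyl)ethan-1-one; 3 ethynyltrimethylsilane
Product: 4 1-{4-hydroxy-3-methoxy-5-[(trimethylsilyl)ethynyl]phenyl}ethan-1-one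
Conditions: PdCl2(PPh3)2 (2 mol%), CuI (4 mol%), Et3N, THF, 40 °C
Reagents that add atoms: none
Why: Sonogashira coupling of an aryl iodide, for which free ortho-iodophenols are standard substrates; the silyl cap prevents double coupling, and any early cyclisation to the 2-silylbenzofuran is harmless because step 3 converges on the same product.

Step 3
Reactants: 4 1-{4-hydroxy-3-methoxy-5-[(trimethylsilyl)ethynyl]phenyl}ethan-1-one
Product: 6 1-(7-methoxy-1-benzofuran-5-yl)ethan-1-one, via ethynylphenol 5 (not isolated)
Conditions: Bu4NF (1 M in THF, 2 equiv), THF, 65 °C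
Reagents that add atoms: none
Why: Fluoride cleaves the alkynyl C–Si bond and the phenoxide present in the basic medium adds 5-endo-dig to the terminal alkyne (fluoride-promoted cycloisomerisation of an ortho-alkynylphenol), which should give the benzofuran unsubstituted at C2 and C3.

Step 4
Reactants: 6 1-(7-methoxy-1-benzofuran-5-yl)ethan-1-one
Product: 7 2-(7-methoxy-1-benzofuran-5-yl)-2-methyl-1,3-dioxolane
Conditions: ethylene glycol (5 equiv), p-TsOH·H2O (5 mol%), toluene, reflux, Dean–Stark trap
Reagents that add atoms: ethylene glycol, OCCO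
Why: Acid-catalysed ketalisation driven by azeotropic removal of water; the dioxolane shields the ketone from n-BuLi in step 7 and from NaBH4 in step 10, and the benzofuran tolerates catalytic sulfonic acid.

Step 5
Reactants: 8 4-bromo-2,6-dimethoxyphenol
Product: 9 5-bromo-1,3-dimethoxy-2-(methoxymethoxy)benzene
Conditions: MOMCl (1.5 equiv), i-Pr2NEt (2 equiv), CH2Cl2, 0 °C → rt
Reagents that add atoms: chloromethyl methyl ether, COCCl
Why: O-Alkylation of the phenol (acetal protection); the methoxymethyl ether is inert to organolithiums, palladium, fluoride, periodate and hydride and falls in the same acid step as the dioxolane.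

Step 6
Reactants: 9 5-bromo-1,3-dimethoxy-2-(methoxymethoxy)benzene
Product: 11 2-[3,5-dimethoxy-4-(methoxymethoxy)phenyl]-4,4,5,5-tetramethyl-1,3,2-dioxaborolane, via aryllithium 10 (not isolated)
Conditions: n-BuLi (1.05 equiv), THF, −78 °C; then i-PrOBpin (1.2 equiv), −78 °C → rt
Reagents that add atoms: 2-isopropoxy-4,4,5,5-tetramethyl-1,3,2-dioxaborolane, CC(C)OB1OC(C)(C)C(C)(C)O1
Why: Bromine–lithium exchange is faster than any deprotonation at −78 °C, and the aryllithium displaces isopropoxide from boron (borylation of an aryllithium with an alkoxyboronate).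

Step 7
Reactants: 7 2-(7-methoxy-1-benzofuran-5-yl)-2-methyl-1,3-dioxolane; 11 2-[3,5-dimethoxy-4-(methoxymethoxy)phenyl]-4,4,5,5-tetramethyl-1,3,2-dioxaborolane; 12 allyl acetate
Product: 15 2-[(2S,3S)-2-[3,5-dimethoxy-4-(methoxymethoxy)phenyl]-7-methoxy-3-(prop-2-en-1-yl)-2-(4,4,5,5-tetramethyl-1,3,2-dioxaborolan-2-yl)-2,3-dihydro-1-benzofuran-5-yl]-2-methyl-1,3-dioxolane, via 2-lithiobenzofuran 13 (not isolated), via lithium boronate 14 (not isolated)
Conditions: 7, n-BuLi (1.05 equiv), THF, −78 °C; 11 (1.0 equiv), −78 → 0 °C; then 12 (1.5 equiv), Pd2(dba)3 (2.5 mol%), BINAP (6 mol%; ligand enantiomer chosen to give (2S,3S)-15), THF, rt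
Reagents that add atoms: none
Why: Proposed new method: deprotonation of 7 at C2 (the most acidic C–H, sp2 and next to O1) gives 13, which adds to the empty orbital on boron of 11 to give the four-coordinate boronate 14; the anionic boron makes the C2=C3 enol ether strongly nucleophilic at C3, which attacks a terminal carbon of the cationic allyl complex [Pd(C3H5)(BINAP)]+ formed from 12 and zerovalent palladium, and as the C3–C9 bond forms the syringyl group shifts from boron to C2 anti-periplanar to the incoming allyl group, leaving neutral three-coordinate boron on C2. The closest known reaction type is the palladium-catalysed enantioselective allylation of indol-2-yl boronate complexes with 1,2-boronate migration; here oxygen, a weaker donor than nitrogen, activates C3, which should be offset by the low aromatic stabilisation of the furan ring. No ring is closed: the dihydrofuran ring is the dearomatised furan ring of 7. C3 is controlled by the chiral diphosphine on palladium, which selects the face of the planar boronate that meets the allyl terminus. C2 is controlled by the substrate, because the 1,2-shift is stereospecifically anti to the new C3–C9 bond, which places the syringyl ring trans to the allyl group and boron cis to it. The step needs allylation at C3 to win over transfer of the benzofuranyl group to palladium (biaryl-type coupling at C2); the pinacol ligand on boron, the absence of hydroxide and of a free coordination site on the bisphosphine allyl cation, and the outer-sphere attack all favour C3. The aryl group rather than a pinacol oxygen migrates because only the B–C bond can align with the orbital developing at C2.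

Step 8
Reactants: 15 2-[(2S,3S)-2-[3,5-dimethoxy-4-(methoxymethoxy)phenyl]-7-methoxy-3-(prop-2-en-1-yl)-2-(4,4,5,5-tetramethyl-1,3,2-dioxaborolan-2-yl)-2,3-dihydro-1-benzofuran-5-yl]-2-methyl-1,3-dioxolane
Product: 16 2-[(2S,3S)-2-[3,5-dimethoxy-4-(methoxymethoxy)phenyl]-7-methoxy-3-(prop-2-en-1-yl)-2,3-dihydro-1-benzofuran-5-yl]-2-methyl-1,3-dioxolane
Conditions: Bu4NF·3H2O (3 equiv), toluene, 45 °C
Reagents that add atoms: none
Why: Fluoride-promoted protodeboronation of a tertiary benzylic boronic ester; fluoride makes boron four-coordinate and water protonates the C2–B bond from the front (retention), so hydrogen should take the place of boron cis to the allyl group and the syringyl ring stays trans to it.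

Step 9
Reactants: 16 2-[(2S,3S)-2-[3,5-dimethoxy-4-(methoxymethoxy)phenyl]-7-methoxy-3-(prop-2-en-1-yl)-2,3-dihydro-1-benzofuran-5-yl]-2-methyl-1,3-dioxolane
Product: 17 2-[(2S,3S)-2-[3,5-dimethoxy-4-(methoxymethoxy)phenyl]-7-methoxy-3-[(1E)-prop-1-en-1-yl]-2,3-dihydro-1-benzofuran-5-yl]-2-methyl-1,3-dioxolane
Conditions: RuHCl(CO)(PPh3)3 (5 mol%), toluene, 80 °C
Reagents that add atoms: none
Why: Ruthenium-hydride-catalysed alkene isomerisation (insertion, then β-hydride elimination) moves the terminal double bond one position inward; a second shift would need hydrometallation toward the hindered, branched C3 and is expected to be much slower, and the alkene geometry does not matter because the alkene is cleaved.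

Step 10
Reactants: 17 2-[(2S,3S)-2-[3,5-dimethoxy-4-(methoxymethoxy)phenyl]-7-methoxy-3-[(1E)-prop-1-en-1-yl]-2,3-dihydro-1-benzofuran-5-yl]-2-methyl-1,3-dioxolane
Product: 20 [(2S,3R)-2-[3,5-dimethoxy-4-(methoxymethoxy)phenyl]-7-methoxy-5-(2-methyl-1,3-dioxolan-2-yl)-2,3-dihydro-1-benzofuran-3-yl]methanol, via diol 18 (not isolated), via aldehyde 19 (not isolated)
Conditions: OsO4 (2 mol%), NaIO4 (4 equiv), 2,6-lutidine (2 equiv), dioxane–H2O 3:1, rt; then NaBH4 (excess), EtOH, 0 °C
Reagents that add atoms: osmium tetroxide, O=[Os](=O)(=O)=O; sodium periodate, [Na+].[O-][I](=O)(=O)=O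
Why: Lemieux–Johnson cleavage (dihydroxylation, then periodate glycol cleavage), buffered with 2,6-lutidine so that the dioxolane survives, followed by borohydride reduction in the same flask; aldehyde 19 is not isolated because its C3–H is benzylic and α to the carbonyl, and enolisation would open the ring by loss of O1.

Step 11
Reactants: 20 [(2S,3R)-2-[3,5-dimethoxy-4-(methoxymethoxy)phenyl]-7-methoxy-5-(2-methyl-1,3-dioxolan-2-yl)-2,3-dihydro-1-benzofuran-3-yl]methanol
Product: 21 1-[(2S,3R)-2-(4-hydroxy-3,5-dimethoxyphenyl)-3-(hydroxymethyl)-7-methoxy-2,3-dihydro-1-benzofuran-5-yl]ethan-1-one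
Conditions: 2 M HCl (aq), THF, 40 °C
Reagents that add atoms: water, O
Why: Acid hydrolysis of the dioxolane (the ketone oxygen comes from water) and of the aryl methoxymethyl acetal in one operation; neither stereocentre takes part, and reversible ionisation of C2–O1, should it occur, favours the trans isomer.

## Compound list

1 | apocynin, 1-(4-hydroxy-3-methoxyphenyl)ethan-1-one | CC(=O)c1ccc(O)c(OC)c1 | starting material
2 | 1-(4-hydroxy-3-iodo-5-methoxyphenyl)ethan-1-one | CC(=O)c1cc(I)c(O)c(OC)c1 | intermediate
3 | ethynyltrimethylsilane | C[Si](C)(C)C#C | starting material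
4 | 1-{4-hydroxy-3-methoxy-5-[(trimethylsilyl)ethynyl]phenyl}ethan-1-one | CC(=O)c1cc(OC)c(O)c(C#C[Si](C)(C)C)c1 | intermediate
5 | 1-(3-ethynyl-4-hydroxy-5-methoxyphenyl)ethan-1-one (formed in the flask, not isolated) | CC(=O)c1cc(OC)c(O)c(C#C)c1 | intermediate
6 | 1-(7-methoxy-1-benzofuran-5-yl)ethan-1-one | CC(=O)c1cc(OC)c2occc2c1 | intermediate
7 | 2-(7-methoxy-1-benzofuran-5-yl)-2-methyl-1,3-dioxolane | CC1(OCCO1)c1cc(OC)c2occc2c1 | intermediate
8 | 4-bromo-2,6-dimethoxyphenol | COc1cc(Br)cc(OC)c1O | starting material
9 | 5-bromo-1,3-dimethoxy-2-(methoxymethoxy)benzene | COCOc1c(OC)cc(Br)cc1OC | intermediate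
10 | [3,5-dimethoxy-4-(methoxymethoxy)phenyl]lithium (formed in the flask, not isolated) | [Li]c1cc(OC)c(OCOC)c(OC)c1 | intermediate
11 | 2-[3,5-dimethoxy-4-(methoxymethoxy)phenyl]-4,4,5,5-tetramethyl-1,3,2-dioxaborolane | COCOc1c(OC)cc(cc1OC)B1OC(C)(C)C(C)(C)O1 | intermediate
12 | allyl acetate (prop-2-en-1-yl acetate) | C=CCOC(C)=O | starting material
13 | [7-methoxy-5-(2-methyl-1,3-dioxolan-2-yl)-1-benzofuran-2-yl]lithium (formed in the flask, not isolated) | [Li]c1cc2cc(C3(C)OCCO3)cc(OC)c2o1 | intermediate
14 | lithium [3,5-dimethoxy-4-(methoxymethoxy)phenyl][7-methoxy-5-(2-methyl-1,3-dioxolan-2-yl)-1-benzofuran-2-yl](2,3-dimethylbutane-2,3-diolato)borate (formed in the flask, not isolated) | [Li+].COCOc1c(OC)cc(cc1OC)[B-]1(OC(C)(C)C(C)(C)O1)c1cc2cc(C3(C)OCCO3)cc(OC)c2o1 | intermediate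
15 | 2-[(2S,3S)-2-[3,5-dimethoxy-4-(methoxymethoxy)phenyl]-7-methoxy-3-(prop-2-en-1-yl)-2-(4,4,5,5-tetramethyl-1,3,2-dioxaborolan-2-yl)-2,3-dihydro-1-benzofuran-5-yl]-2-methyl-1,3-dioxolane (aryl trans to allyl, boron cis to allyl) | COCOc1c(OC)cc(cc1OC)[C@@]2(B3OC(C)(C)C(C)(C)O3)Oc4c(OC)cc(C5(C)OCCO5)cc4[C@@H]2CC=C | intermediate
16 | 2-[(2S,3S)-2-[3,5-dimethoxy-4-(methoxymethoxy)phenyl]-7-methoxy-3-(prop-2-en-1-yl)-2,3-dihydro-1-benzofuran-5-yl]-2-methyl-1,3-dioxolane (trans) | COCOc1c(OC)cc(cc1OC)[C@H]2Oc3c(OC)cc(C4(C)OCCO4)cc3[C@@H]2CC=C | intermediate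
17 | 2-[(2S,3S)-2-[3,5-dimethoxy-4-(methoxymethoxy)phenyl]-7-methoxy-3-[(1E)-prop-1-en-1-yl]-2,3-dihydro-1-benzofuran-5-yl]-2-methyl-1,3-dioxolane (trans; the Z isomer would serve equally) | COCOc1c(OC)cc(cc1OC)[C@H]2Oc3c(OC)cc(C4(C)OCCO4)cc3[C@@H]2/C=C/C | intermediate
18 | 1-[(2S,3R)-2-[3,5-dimethoxy-4-(methoxymethoxy)phenyl]-7-methoxy-5-(2-methyl-1,3-dioxolan-2-yl)-2,3-dihydro-1-benzofuran-3-yl]propane-1,2-diol (side-chain carbinol centres unassigned; formed in the flask, not isolated) | COCOc1c(OC)cc(cc1OC)[C@H]2Oc3c(OC)cc(C4(C)OCCO4)cc3[C@@H]2C(O)C(C)O | intermediate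
19 | (2S,3S)-2-[3,5-dimethoxy-4-(methoxymethoxy)phenyl]-7-methoxy-5-(2-methyl-1,3-dioxolan-2-yl)-2,3-dihydro-1-benzofuran-3-carbaldehyde (trans; formed in the flask, not isolated) | COCOc1c(OC)cc(cc1OC)[C@H]2Oc3c(OC)cc(C4(C)OCCO4)cc3[C@@H]2C=O | intermediate
20 | [(2S,3R)-2-[3,5-dimethoxy-4-(methoxymethoxy)phenyl]-7-methoxy-5-(2-methyl-1,3-dioxolan-2-yl)-2,3-dihydro-1-benzofuran-3-yl]methanol (trans) | COCOc1c(OC)cc(cc1OC)[C@H]2Oc3c(OC)cc(C4(C)OCCO4)cc3[C@@H]2CO | intermediate
21 | 1-[(2S,3R)-2-(4-hydroxy-3,5-dimethoxyphenyl)-3-(hydroxymethyl)-7-methoxy-2,3-dihydro-1-benzofuran-5-yl]ethan-1-one | COc1cc([C@H]2Oc3c(OC)cc(C(C)=O)cc3[C@@H]2CO)cc(OC)c1O | target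

## Step count and risk

Total step count: 11. Longest linear sequence: 9 steps (steps 1 to 4 and 7 to 11, from apocynin 1); the boronic ester arm (steps 5 and 6) joins at step 7.

**Step 7 (key step, proposed new method).**
- What may go wrong: insufficient nucleophilicity at C3 (an enol ether in place of the enamine of the indole precedent), so that the boronate simply reverts to 7 and 11 on work-up. Alternatively, transfer of the benzofuranyl group from boron to palladium and allylation at C2 with loss of the three-component pathway. Poor facial selectivity at C3 is also possible, because the chiral ligand sits on the electrophile and not on the prochiral carbon.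
- Fallback (known chemistry; sets out from 2 and 9, returns at 20): the C2–C3 bond is made by intramolecular carbene C–H insertion instead. Aryllithium 10, made from 9 as in step 6, is quenched with paraformaldehyde to give [3,5-dimethoxy-4-(methoxymethoxy)phenyl]methanol F1. Mitsunobu etherification of iodophenol 2 with F1 (PPh3, DIAD, THF) gives the aryl benzyl ether F2, which is ketalised (ethylene glycol, PPTS, benzene, Dean–Stark trap) to dioxolane F3. Coupling of F3 with the Reformatsky reagent BrZnCH2CO2Me (Pd(dba)2, Q-Phos, THF) gives methyl arylacetate F4. Diazo transfer (p-acetamidobenzenesulfonyl azide, DBU, MeCN) gives aryldiazoacetate F5, which is identical with A3. Rh2(R-PTTL)4 (or its enantiomer, whichever gives 2S) in toluene at low temperature should insert the carbene into the benzylic O–CH2 bond to give mainly the cis ester F6. NaOMe in MeOH added to the crude product epimerises C3 to the trans ester F7, which is identical with A4. Reduction of F7 with LiAlH4 in THF gives 20, which rejoins the route at step 11.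

**Step 8.**
- What may go wrong: partial loss of configuration at C2, because the C2–B bond is benzylic and oxygen-substituted and may be protonated through a carbanion-like, non-concerted path. The fully substituted centre may also react slowly.
- Fallback (sets out from 15, returns at 21): control of C2 is moved from the stereospecific protonation to thermodynamics. The C2 epimer of 16, the cis allyl compound F8, is not separated but carried with 16 through steps 9 to 11. This gives in turn the cis propenyl compound F9, the cis diol F10 and the cis aldehyde F11 (both formed in the flask only), the cis alcohol F12 and finally the cis phenol ketone F13 beside 21. The mixture of 21 and F13 is then stirred with CF3CO2H in CH2Cl2. With the phenol free, the C2–O1 bond para to it ionises reversibly to a quinone-methide-like benzylic cation that stays tethered to the ring A phenol, C3 is untouched, and reclosure should give the more stable trans isomer 21. This correction holds only as long as aldehyde F11 does not enolise, which is the same demand as for 19.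

**Step 10 (together with step 9, which feeds it).**
- What may go wrong: in step 9, a second migration of the double bond into conjugation with ring A, which would erase C3. In step 10, enolisation of aldehyde 19 before reduction, with ring opening by loss of the O1 phenoxide. Partial hydrolysis of the dioxolane in the periodate medium is a further risk, since the freed ketone would then be reduced.
- Fallback (sets out from 16, returns at 20; bypasses steps 9 and 10 and never forms an aldehyde): Tsuji–Wacker oxidation of the terminal alkene of 16 (PdCl2, CuCl, O2, DMF–H2O) gives methyl ketone F14. Baeyer–Villiger oxidation with buffered mCPBA (NaHCO3, CH2Cl2), in which the primary carbon C9 migrates in preference to methyl, gives acetate F15. K2CO3 in MeOH then releases 20.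

**Step 11.**
- What may go wrong: acid-induced ionisation of the C2–O1 bond once the phenol is free, followed by capture of the cation by solvent or by another molecule. Alternatively, incomplete cleavage of the methoxymethyl ether under conditions mild enough for the ring.
- Fallback (sets out from 20, returns at 21): the two masks are removed separately. PPTS in wet acetone cleaves only the dioxolane and gives the methoxymethyl ether ketone F16. The methoxymethyl group is then removed under non-hydrolytic, thiol-scavenged Lewis acid conditions (ZnBr2, n-PrSH, CH2Cl2, 0 °C), in which the oxocarbenium fragment is trapped as a thioacetal, giving 21.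

## Further compounds

F1 | step 7 | [3,5-dimethoxy-4-(methoxymethoxy)phenyl]methanol | COCOc1c(OC)cc(CO)cc1OC
F2 | step 7 | 1-[4-{[3,5-dimethoxy-4-(methoxymethoxy)phenyl]methoxy}-3-iodo-5-methoxyphenyl]ethan-1-one | CC(=O)c1cc(I)c(OCc2cc(OC)c(OCOC)c(OC)c2)c(OC)c1
F3 | step 7 | 2-[4-{[3,5-dimethoxy-4-(methoxymethoxy)phenyl]methoxy}-3-iodo-5-methoxyphenyl]-2-methyl-1,3-dioxolane | CC1(OCCO1)c1cc(I)c(OCc2cc(OC)c(OCOC)c(OC)c2)c(OC)c1
F4 | step 7 | methyl 2-[2-{[3,5-dimethoxy-4-(methoxymethoxy)phenyl]methoxy}-3-methoxy-5-(2-methyl-1,3-dioxolan-2-yl)phenyl]acetate | COC(=O)Cc1cc(C2(C)OCCO2)cc(OC)c1OCc1cc(OC)c(OCOC)c(OC)c1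
F5 | step 7 | methyl 2-diazo-2-[2-{[3,5-dimethoxy-4-(methoxymethoxy)phenyl]methoxy}-3-methoxy-5-(2-methyl-1,3-dioxolan-2-yl)phenyl]acetate | COC(=O)C(=[N+]=[N-])c1cc(C2(C)OCCO2)cc(OC)c1OCc1cc(OC)c(OCOC)c(OC)c1
F6 | step 7 | methyl (2S,3R)-2-[3,5-dimethoxy-4-(methoxymethoxy)phenyl]-7-methoxy-5-(2-methyl-1,3-dioxolan-2-yl)-2,3-dihydro-1-benzofuran-3-carboxylate (cis) | COCOc1c(OC)cc(cc1OC)[C@H]2Oc3c(OC)cc(C4(C)OCCO4)cc3[C@H]2C(=O)OC
F7 | step 7 | methyl (2S,3S)-2-[3,5-dimethoxy-4-(methoxymethoxy)phenyl]-7-methoxy-5-(2-methyl-1,3-dioxolan-2-yl)-2,3-dihydro-1-benzofuran-3-carboxylate (trans) | COCOc1c(OC)cc(cc1OC)[C@H]2Oc3c(OC)cc(C4(C)OCCO4)cc3[C@@H]2C(=O)OC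
F8 | step 8 | 2-[(2R,3S)-2-[3,5-dimethoxy-4-(methoxymethoxy)phenyl]-7-methoxy-3-(prop-2-en-1-yl)-2,3-dihydro-1-benzofuran-5-yl]-2-methyl-1,3-dioxolane (cis) | COCOc1c(OC)cc(cc1OC)[C@@H]2Oc3c(OC)cc(C4(C)OCCO4)cc3[C@@H]2CC=C
F9 | step 8 | 2-[(2R,3S)-2-[3,5-dimethoxy-4-(methoxymethoxy)phenyl]-7-methoxy-3-[(1E)-prop-1-en-1-yl]-2,3-dihydro-1-benzofuran-5-yl]-2-methyl-1,3-dioxolane (cis) | COCOc1c(OC)cc(cc1OC)[C@@H]2Oc3c(OC)cc(C4(C)OCCO4)cc3[C@@H]2/C=C/C
F10 | step 8 | 1-[(2R,3R)-2-[3,5-dimethoxy-4-(methoxymethoxy)phenyl]-7-methoxy-5-(2-methyl-1,3-dioxolan-2-yl)-2,3-dihydro-1-benzofuran-3-yl]propane-1,2-diol (cis; side-chain carbinol centres unassigned) | COCOc1c(OC)cc(cc1OC)[C@@H]2Oc3c(OC)cc(C4(C)OCCO4)cc3[C@@H]2C(O)C(C)O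
F11 | step 8 | (2R,3S)-2-[3,5-dimethoxy-4-(methoxymethoxy)phenyl]-7-methoxy-5-(2-methyl-1,3-dioxolan-2-yl)-2,3-dihydro-1-benzofuran-3-carbaldehyde (cis) | COCOc1c(OC)cc(cc1OC)[C@@H]2Oc3c(OC)cc(C4(C)OCCO4)cc3[C@@H]2C=O
F12 | step 8 | [(2R,3R)-2-[3,5-dimethoxy-4-(methoxymethoxy)phenyl]-7-methoxy-5-(2-methyl-1,3-dioxolan-2-yl)-2,3-dihydro-1-benzofuran-3-yl]methanol (cis) | COCOc1c(OC)cc(cc1OC)[C@@H]2Oc3c(OC)cc(C4(C)OCCO4)cc3[C@@H]2CO
F13 | step 8 | 1-[(2R,3R)-2-(4-hydroxy-3,5-dimethoxyphenyl)-3-(hydroxymethyl)-7-methoxy-2,3-dihydro-1-benzofuran-5-yl]ethan-1-one (cis) | COc1cc([C@@H]2Oc3c(OC)cc(C(C)=O)cc3[C@@H]2CO)cc(OC)c1O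
F14 | step 10 | 1-[(2S,3S)-2-[3,5-dimethoxy-4-(methoxymethoxy)phenyl]-7-methoxy-5-(2-methyl-1,3-dioxolan-2-yl)-2,3-dihydro-1-benzofuran-3-yl]propan-2-one | COCOc1c(OC)cc(cc1OC)[C@H]2Oc3c(OC)cc(C4(C)OCCO4)cc3[C@@H]2CC(C)=O
F15 | step 10 | [(2S,3R)-2-[3,5-dimethoxy-4-(methoxymethoxy)phenyl]-7-methoxy-5-(2-methyl-1,3-dioxolan-2-yl)-2,3-dihydro-1-benzofuran-3-yl]methyl acetate | COCOc1c(OC)cc(cc1OC)[C@H]2Oc3c(OC)cc(C4(C)OCCO4)cc3[C@@H]2COC(C)=O
F16 | step 11 | 1-[(2S,3R)-2-[3,5-dimethoxy-4-(methoxymethoxy)phenyl]-3-(hydroxymethyl)-7-methoxy-2,3-dihydro-1-benzofuran-5-yl]ethan-1-one | COCOc1c(OC)cc(cc1OC)[C@H]2Oc3c(OC)cc(C(C)=O)cc3[C@@H]2CO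
A1 | alternative 1 | methyl 3-[(1S,2R)-1-[3,5-dimethoxy-4-(triisopropylsilyloxy)phenyl]-1-hydroxy-3-(trityloxy)propan-2-yl]-4-fluoro-5-methoxybenzoate | COc1cc([C@@H](O)[C@@H](COC(c2ccccc2)(c2ccccc2)c2ccccc2)c2cc(C(=O)OC)cc(OC)c2F)cc(OC)c1O[Si](C(C)C)(C(C)C)C(C)C
A2 | alternative 1 | methyl (2S,3R)-2-[3,5-dimethoxy-4-(triisopropylsilyloxy)phenyl]-7-methoxy-3-(trityloxymethyl)-2,3-dihydro-1-benzofuran-5-carboxylate | COc1cc([C@H]2Oc3c(OC)cc(C(=O)OC)cc3[C@@H]2COC(c4ccccc4)(c4ccccc4)c4ccccc4)cc(OC)c1O[Si](C(C)C)(C(C)C)C(C)C
A3 | alternative 2 | methyl 2-diazo-2-[2-{[3,5-dimethoxy-4-(methoxymethoxy)phenyl]methoxy}-3-methoxy-5-(2-methyl-1,3-dioxolan-2-yl)phenyl]acetate | COC(=O)C(=[N+]=[N-])c1cc(C2(C)OCCO2)cc(OC)c1OCc1cc(OC)c(OCOC)c(OC)c1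
A4 | alternative 2 | methyl (2S,3S)-2-[3,5-dimethoxy-4-(methoxymethoxy)phenyl]-7-methoxy-5-(2-methyl-1,3-dioxolan-2-yl)-2,3-dihydro-1-benzofuran-3-carboxylate (trans) | COc1cc([C@H]2Oc3c(OC)cc(C4(C)OCCO4)cc3[C@@H]2C(=O)OC)cc(OC)c1OCOC
A5 | alternative 3 | tert-butyldimethyl{[(2E)-3-(4,4,5,5-tetramethyl-1,3,2-dioxaborolan-2-yl)prop-2-en-1-yl]oxy}silane | CC(C)(C)[Si](C)(C)OC/C=C/B1OC(C)(C)C(C)(C)O1
A6 | alternative 3 | 2-[3-bromo-5-methoxy-4-(methoxymethoxy)phenyl]-2-methyl-1,3-dioxolane | CC1(OCCO1)c1cc(Br)c(OCOC)c(OC)c1
A7 | alternative 3 | tert-butyl{[(2R,3S)-3-[3,5-dimethoxy-4-(methoxymethoxy)phenyl]-2-[3-methoxy-2-(methoxymethoxy)-5-(2-methyl-1,3-dioxolan-2-yl)phenyl]-3-(4,4,5,5-tetramethyl-1,3,2-dioxaborolan-2-yl)propyl]oxy}dimethylsilane | COCOc1c(OC)cc(cc1OC)[C@@H](B2OC(C)(C)C(C)(C)O2)[C@@H](CO[Si](C)(C)C(C)(C)C)c3cc(C4(C)OCCO4)cc(OC)c3OCOC
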